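The naphthoquinone is numbered C1(=O), C2(OH), C3(alkyl), C4(=O), C4a, C8a; ring A is the benzo ring and ring B the quinone ring.
Retrosynthesis: C2–OH is masked as OMe. Ring B is cut at C1–C8a, which contracts the naphthoquinone to a 4-hydroxy-4-phenylcyclobutenone. Then the ester C(=O)–O bond, the cyclobutenone C3–CH2 bond and the C4–phenyl bond are cut, leading back to dimethyl squarate, phenyllithium, a neopentyl glycol iodide and acid 7.
Enabling feature: C1(=O)–C2(O)=C3(alkyl)–C4(=O) of ring B is a fully substituted four-carbon chain on an unsubstituted ring A, i.e. the four carbons of a squarate plus a phenyl group. The strained ring opens at C1–C4 to a vinylketene whose ketene carbon C1 lies next to a phenyl ortho carbon (C8a).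
Forward: squarate + PhLi (C4–C4a) and silyl cap, alkyllithium addition with carbonyl transposition (C3–CH2), desilylation, esterification with 7, ring expansion/oxidation (ring B), then hydrolysis of the vinylogous ester.
Stereochemistry: the only stereocentre (C6 of the acid, S) comes from Katsuki–Sharpless epoxidation of geraniol with L-(+)-diethyl tartrate and reductive opening to (S)-linalool. The 2E alkene comes from E-selective SeO2 oxidation.
Key step: step 12

Assumption: the carbinol carbon of cyclobutenones 13–21 is racemic, so 21 should be a pair of epimers at that carbon; this has no consequence because the carbon becomes sp2 C4 in step 12.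

Step 1
Reactants: 1 geraniol
Product: 2 (2S,3S)-2,3-epoxygeraniol
Conditions: Ti(OiPr)4 (5 mol %), L-(+)-diethyl tartrate (7 mol %), t-BuOOH (anhydrous, in decane), 4 Å molecular sieves, CH2Cl2, −20 °C
Reagents that add atoms: tert-butyl hydroperoxide, CC(C)(C)OO
Why: Katsuki–Sharpless asymmetric epoxidation: the titanium tartrate complex binds the allylic hydroxyl, so only the 2,3-alkene reacts, and L-(+)-diethyl tartrate should give the (2S,3S)-epoxide, whose C3–O bond is the later carbinol C–O bond of the target.

Step 2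
Reactants: 2 (2S,3S)-2,3-epoxygeraniol
Product: 3 (2R,3S)-2-(iodomethyl)-3-methyl-3-(4-methylpent-3-en-1-yl)oxirane
Conditions: I2, PPh3, imidazole, Et2O–MeCN, 0 °C
Reagents that add atoms: iodine, [I][I]
Why: Garegg–Samuelsson (Appel-type) iodination is an SN2 displacement at the primary carbon under near-neutral conditions, so the epoxide and both stereocentres stay untouched (the C2 descriptor becomes R only because CH2I outranks C3).

Step 3
Reactants: 3 (2R,3S)-2-(iodomethyl)-3-methyl-3-(4-methylpent-3-en-1-yl)oxirane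
Product: 4 (S)-(+)-linalool
Conditions: Zn dust, EtOH, reflux
Reagents that add atoms: none
Why: Reductive β-elimination of a 2,3-epoxy iodide: zinc inserts into the C–I bond and the carbon–zinc bond expels the epoxide oxygen from C2, which forms the vinyl group and leaves the C3–O bond, and so the S configuration, intact.

Step 4
Reactants: 4 (S)-(+)-linalool
Product: 6 (2E,6S)-6-hydroxy-2,6-dimethylocta-2,7-dienal, via allylic diol 5 (not isolated)
Conditions: SeO2 (0.2 equiv), t-BuOOH (in decane), salicylic acid (0.1 equiv), CH2Cl2, rt; crude product, then MnO2 (excess), CH2Cl2, rt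
Reagents that add atoms: tert-butyl hydroperoxide, CC(C)(C)OO (oxygen relayed through catalytic SeO2)
Why: Catalytic SeO2 allylic oxidation (ene reaction, then [2,3]-sigmatropic shift) attacks the E-methyl group of the trisubstituted alkene, the vinyl group has no allylic hydrogen, and MnO2 oxidises only the primary allylic alcohol, so alcohol and aldehyde from the first stage converge on the enal.

Step 5
Reactants: 6 (2E,6S)-6-hydroxy-2,6-dimethylocta-2,7-dienal
Product: 7 (2E,6S)-6-hydroxy-2,6-dimethylocta-2,7-dienoic acid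
Conditions: NaClO2, NaH2PO4, 2-methylbut-2-ene, t-BuOH–H2O, 0 °C to rt
Reagents that add atoms: sodium chlorite, [Na+].[O-]Cl=O
Why: Pinnick oxidation converts the enal into the acid without touching the alkene geometry or the tertiary allylic alcohol, and 2-methylbut-2-ene removes HOCl before it can add to the vinyl group.

Step 6
Reactants: 8 2,2-dimethylpropane-1,3-diol
Product: 9 3-(tert-butyldimethylsilyloxy)-2,2-dimethylpropan-1-ol
Conditions: TBSCl (1 equiv), imidazole, 8 (3 equiv), DMF, 0 °C to rt
Reagents that add atoms: tert-butyldimethylsilyl chloride, CC(C)(C)[Si](C)(C)Cl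
Why: Statistical monosilylation of a cheap symmetric diol used in excess should favour the monoether, and the surplus water-soluble diol is washed out.

Step 7
Reactants: 9 3-(tert-butyldimethylsilyloxy)-2,2-dimethylpropan-1-ol
Product: 10 tert-butyl(3-iodo-2,2-dimethylpropoxy)dimethylsilane
Conditions: I2, PPh3, imidazole, toluene, 100 °C
Reagents that add atoms: iodine, [I][I]
Why: Garegg–Samuelsson iodination: the neopentyl-type alkoxyphosphonium salt needs heat for the SN2 step, but it has no β-hydrogen to eliminate and forms no free cation that could rearrange.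

Step 8
Reactants: 11 dimethyl squarate; 12 phenyllithium
Product: 14 2,3-dimethoxy-4-phenyl-4-(triethylsilyloxy)cyclobut-2-en-1-one, via lithium alkoxide 13 (not isolated)
Conditions: 12 (1.05 equiv, in Bu2O), THF, −78 °C; then Et3SiOTf, −78 to 0 °C
Reagents that add atoms: triethylsilyl triflate, CC[Si](CC)(CC)OS(=O)(=O)C(F)(F)F
Why: 1,2-Addition of an aryllithium to a squarate ester stops after one addition at −78 °C because the alkoxide deactivates the remaining vinylogous ester carbonyl, and the alkoxide is silylated in the same flask; the new carbinol carbon is racemic and is flattened later.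

Step 9
Reactants: 10 tert-butyl(3-iodo-2,2-dimethylpropoxy)dimethylsilane; 14 2,3-dimethoxy-4-phenyl-4-(triethylsilyloxy)cyclobut-2-en-1-one
Product: 18 3-[3-(tert-butyldimethylsilyloxy)-2,2-dimethylpropyl]-2-methoxy-4-phenyl-4-(triethylsilyloxy)cyclobut-2-en-1-one, via organolithium 15 (not isolated), via adduct alkoxide 16 (not isolated), via allylic trifluoroacetate 17 (not isolated)
Conditions: 10, t-BuLi (2 equiv), Et2O–pentane, −78 °C; 14 in THF, −78 °C; (CF3CO)2O, −78 °C; then aq. NaHCO3, to rt
Reagents that add atoms: water, O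
Why: Iodine–lithium exchange gives the neopentyl-type organolithium 15, which adds 1,2 to the strained vinylogous ester carbonyl of 14, and selective trifluoroacetylation of the new alkoxide lets only that C–O bond ionise to a methoxy-stabilised cyclobutenyl cation, which water captures at the distal methoxy carbon with loss of methanol (Stork–Danheiser-type addition and 1,3-carbonyl transposition as used on squarate adducts), so the alkyl group ends next to the phenyl carbinol carbon and OMe next to the carbonyl; a direct conjugate addition–elimination would give the same constitution.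

Step 10
Reactants: 18 3-[3-(tert-butyldimethylsilyloxy)-2,2-dimethylpropyl]-2-methoxy-4-phenyl-4-(triethylsilyloxy)cyclobut-2-en-1-one
Product: 19 4-hydroxy-3-(3-hydroxy-2,2-dimethylpropyl)-2-methoxy-4-phenylcyclobut-2-en-1-one
Conditions: HF·pyridine, pyridine, THF, 0 °C to rt
Reagents that add atoms: none
Why: Fluoride-driven cleavage of both silyl ethers in a pyridine-buffered medium avoids both alkoxide-triggered ring opening and acid-triggered ionisation of the 4-hydroxycyclobutenone.

Step 11
Reactants: 7 (2E,6S)-6-hydroxy-2,6-dimethylocta-2,7-dienoic acid; 19 4-hydroxy-3-(3-hydroxy-2,2-dimethylpropyl)-2-methoxy-4-phenylcyclobut-2-en-1-one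
Product: 21 3-(4-hydroxy-2-methoxy-3-oxo-4-phenylcyclobut-1-en-1-yl)-2,2-dimethylpropyl (2E,6S)-6-hydroxy-2,6-dimethylocta-2,7-dienoate, via mixed anhydride 20 (not isolated)
Conditions: 7, 2,4,6-Cl3C6H2COCl, Et3N, toluene, rt; then 19, DMAP, toluene, rt
Reagents that add atoms: none
Why: Yamaguchi esterification: DMAP passes the acyl group of 20 to the only primary hydroxyl while the two tertiary hydroxyls are too hindered to compete at rt, and at this oxidation level the methoxy carbon is not an electrophilic vinylogous ester carbon, so the free primary alcohol of 19 cannot cyclise onto it as it could in a 2-methoxyquinone.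

Step 12
Reactants: 21 3-(4-hydroxy-2-methoxy-3-oxo-4-phenylcyclobut-1-en-1-yl)-2,2-dimethylpropyl (2E,6S)-6-hydroxy-2,6-dimethylocta-2,7-dienoate
Product: 25 3-(3-methoxy-1,4-dioxo-1,4-dihydronaphthalen-2-yl)-2,2-dimethylpropyl (2E,6S)-6-hydroxy-2,6-dimethylocta-2,7-dienoate, via vinylketene 22 (not isolated), via bicyclic dienone 23 (not isolated), via hydroquinone 24 (not isolated)
Conditions: degassed p-xylene (0.01 M), 138 °C; cool to rt, then Ag2O, rt
Reagents that add atoms: none
Why: Heat opens the strained four-membered ring of 21 by conrotatory 4π electrocyclic cleavage of its C1–C4 bond, and because the C4 hydroxyl (the stronger donor) rotates outward, the phenyl group turns inward and comes to lie next to the ketene carbon of 22. The ketene carbon (future C1, whose neighbour C2 carries OMe) then bonds to an ortho carbon of the phenyl ring (future C8a) in a disrotatory 6π electrocyclisation, the mode by which six-membered ring B closes; enolisation of dienone 23 restores the aromaticity of ring A and gives hydroquinone 24, from which Ag2O takes two hydrogens. The closest known reaction type is the Moore ring expansion of 4-aryl-4-hydroxycyclobutenones to annulated hydroquinones, and 21 belongs to that substrate class (a 2-alkoxy-4-aryl-4-hydroxycyclobutenone). No lasting stereocentre is made: the racemic carbinol carbon becomes sp2 C4, the C8a–H centre of 23 is erased on enolisation, and the remote 6S carbinol and the 2E enoate are spectators under neutral thermolysis. The step needs torquoselectivity (secured by the hydroxyl donor), OMe at C2 and alkyl at C3 (fixed in 21 by step 9, the two ortho positions of the phenyl ring being equivalent), and ring closure faster than capture of the ketene by hydroxyl groups (secured by high dilution and by both free hydroxyls being tertiary). Release of ring strain and regained aromaticity make the sequence irreversible, so one operation should deliver ring B with all four of its carbons correctly substituted.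

Step 13
Reactants: 25 3-(3-methoxy-1,4-dioxo-1,4-dihydronaphthalen-2-yl)-2,2-dimethylpropyl (2E,6S)-6-hydroxy-2,6-dimethylocta-2,7-dienoate
Product: 27 3-(3-hydroxy-1,4-dioxo-1,4-dihydronaphthalen-2-yl)-2,2-dimethylpropyl (2E,6S)-6-hydroxy-2,6-dimethylocta-2,7-dienoate (target), via lithium quinonolate 26 (not isolated)
Conditions: LiOH, THF–H2O, 0 °C; then cold dilute HCl to pH 4
Reagents that add atoms: lithium hydroxide, [Li+].[OH-]
Why: Addition–elimination hydrolysis of a vinylogous ester: hydroxide should attack quinone C2 much faster than the carbonyl of an α-branched, conjugated ester of a neopentyl-type alcohol, the delocalised anion 26 resists further attack, and the mild acidification spares the tertiary allylic alcohol.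

Compound list
1 | geraniol | CC(C)=CCC/C(C)=C/CO | starting material
2 | (2S,3S)-2,3-epoxygeraniol | OC[C@@H]1O[C@@]1(C)CCC=C(C)C | intermediate
3 | (2R,3S)-2-(iodomethyl)-3-methyl-3-(4-methylpent-3-en-1-yl)oxirane | IC[C@@H]1O[C@@]1(C)CCC=C(C)C | intermediate
4 | (S)-(+)-linalool | C=C[C@@](C)(O)CCC=C(C)C | intermediate
5 | (2E,6S)-2,6-dimethylocta-2,7-diene-1,6-diol | C=C[C@@](C)(O)CC/C=C(\C)CO | intermediate
6 | (2E,6S)-6-hydroxy-2,6-dimethylocta-2,7-dienal | C=C[C@@](C)(O)CC/C=C(\C)C=O | intermediate
7 | (2E,6S)-6-hydroxy-2,6-dimethylocta-2,7-dienoic acid | C=C[C@@](C)(O)CC/C=C(\C)C(=O)O | intermediate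
8 | 2,2-dimethylpropane-1,3-diol | CC(C)(CO)CO | starting material
9 | 3-(tert-butyldimethylsilyloxy)-2,2-dimethylpropan-1-ol | CC(C)(CO)CO[Si](C)(C)C(C)(C)C | intermediate
10 | tert-butyl(3-iodo-2,2-dimethylpropoxy)dimethylsilane | CC(C)(CI)CO[Si](C)(C)C(C)(C)C | intermediate
11 | dimethyl squarate (3,4-dimethoxycyclobut-3-ene-1,2-dione) | COC1=C(OC)C(=O)C1=O | starting material
12 | phenyllithium | [Li]c1ccccc1 | starting material
13 | lithium 2,3-dimethoxy-4-oxo-1-phenylcyclobut-2-en-1-olate (racemic) | COC1=C(OC)C([O-])(c2ccccc2)C1=O.[Li+] | intermediate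
14 | 2,3-dimethoxy-4-phenyl-4-(triethylsilyloxy)cyclobut-2-en-1-one (racemic) | COC1=C(OC)C(O[Si](CC)(CC)CC)(c2ccccc2)C1=O | intermediate
15 | [3-(tert-butyldimethylsilyloxy)-2,2-dimethylpropyl]lithium | [Li]CC(C)(C)CO[Si](C)(C)C(C)(C)C | intermediate
16 | lithium 1-[3-(tert-butyldimethylsilyloxy)-2,2-dimethylpropyl]-2,3-dimethoxy-4-phenyl-4-(triethylsilyloxy)cyclobut-2-en-1-olate | COC1=C(OC)C([O-])(CC(C)(C)CO[Si](C)(C)C(C)(C)C)C1(O[Si](CC)(CC)CC)c1ccccc1.[Li+] | intermediate
17 | 1-[3-(tert-butyldimethylsilyloxy)-2,2-dimethylpropyl]-2,3-dimethoxy-4-phenyl-4-(triethylsilyloxy)cyclobut-2-en-1-yl trifluoroacetate | COC1=C(OC)C(OC(=O)C(F)(F)F)(CC(C)(C)CO[Si](C)(C)C(C)(C)C)C1(O[Si](CC)(CC)CC)c1ccccc1 | intermediate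
18 | 3-[3-(tert-butyldimethylsilyloxy)-2,2-dimethylpropyl]-2-methoxy-4-phenyl-4-(triethylsilyloxy)cyclobut-2-en-1-one (racemic) | COC1=C(CC(C)(C)CO[Si](C)(C)C(C)(C)C)C(O[Si](CC)(CC)CC)(c2ccccc2)C1=O | intermediate
19 | 4-hydroxy-3-(3-hydroxy-2,2-dimethylpropyl)-2-methoxy-4-phenylcyclobut-2-en-1-one (racemic) | COC1=C(CC(C)(C)CO)C(O)(c2ccccc2)C1=O | intermediate
20 | (2E,6S)-6-hydroxy-2,6-dimethylocta-2,7-dienoic 2,4,6-trichlorobenzoic anhydride | C=C[C@@](C)(O)CC/C=C(\C)C(=O)OC(=O)c1c(Cl)cc(Cl)cc1Cl | intermediate
21 | 3-(4-hydroxy-2-methoxy-3-oxo-4-phenylcyclobut-1-en-1-yl)-2,2-dimethylpropyl (2E,6S)-6-hydroxy-2,6-dimethylocta-2,7-dienoate (both epimers at the ring carbinol carbon) | C=C[C@@](C)(O)CC/C=C(\C)C(=O)OCC(C)(C)CC1=C(OC)C(=O)C1(O)c1ccccc1 | intermediate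
22 | vinylketene O=C=C(OMe)–C(alkyl)=C(OH)Ph, E enol with phenyl cis to the ketene-bearing carbon | C=C[C@@](C)(O)CC/C=C(\C)C(=O)OCC(C)(C)C/C(C(OC)=C=O)=C(\O)c1ccccc1 | intermediate
23 | 4-hydroxy-2-methoxy-3-alkyl-8aH-naphthalen-1-one (dienone before enolisation) | C=C[C@@](C)(O)CC/C=C(\C)C(=O)OCC(C)(C)CC1=C(OC)C(=O)C2C=CC=CC2=C1O | intermediate
24 | 3-(1,4-dihydroxy-3-methoxynaphthalen-2-yl)-2,2-dimethylpropyl (2E,6S)-6-hydroxy-2,6-dimethylocta-2,7-dienoate | C=C[C@@](C)(O)CC/C=C(\C)C(=O)OCC(C)(C)Cc1c(OC)c(O)c2ccccc2c1O | intermediate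
25 | 3-(3-methoxy-1,4-dioxo-1,4-dihydronaphthalen-2-yl)-2,2-dimethylpropyl (2E,6S)-6-hydroxy-2,6-dimethylocta-2,7-dienoate | C=C[C@@](C)(O)CC/C=C(\C)C(=O)OCC(C)(C)CC1=C(OC)C(=O)c2ccccc2C1=O | intermediate
26 | lithium salt of the target (quinon-2-olate) | C=C[C@@](C)(O)CC/C=C(\C)C(=O)OCC(C)(C)CC1=C([O-])C(=O)c2ccccc2C1=O.[Li+] | intermediate
27 | 3-(3-hydroxy-1,4-dioxo-1,4-dihydronaphthalen-2-yl)-2,2-dimethylpropyl (2E,6S)-6-hydroxy-2,6-dimethylocta-2,7-dienoate | C=C[C@@](C)(O)CC/C=C(\C)C(=O)OCC(C)(C)CC1=C(O)C(=O)c2ccccc2C1=O | target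

Total step count: 13. Longest linear sequence: 8 steps (steps 1–5 and 11–13, from geraniol).

Steps most likely to fail

Step 9. The organolithium may add slowly to a carbonyl flanked by a fully substituted carbon, giving it time to decay by γ-elimination or by silyl shift from oxygen to carbon. The triethylsilyl group may also migrate from the C4 oxygen to the neighbouring new alkoxide, after which the wrong C–O bond would ionise. The fallback reverses the order of the two additions and uses a cyclobutenedione monoacetal. It sets out from 11 (with 10 and 12) and comes back at 19.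
- Organolithium 15, made from 10 as before, is added to unhindered 11 in THF at −78 °C. This gives 4-[3-(tert-butyldimethylsilyloxy)-2,2-dimethylpropyl]-4-hydroxy-2,3-dimethoxycyclobut-2-en-1-one F1.
- (CF3CO)2O followed by methanol turns it into 2-[3-(tert-butyldimethylsilyloxy)-2,2-dimethylpropyl]-3,4,4-trimethoxycyclobut-2-en-1-one F2, in which the more electrophilic carbonyl is masked as its dimethyl acetal.
- Phenyllithium 12 adds to the only free carbonyl to give 2-[3-(tert-butyldimethylsilyloxy)-2,2-dimethylpropyl]-3,4,4-trimethoxy-1-phenylcyclobut-2-en-1-ol F3.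
- Aqueous HF in MeCN cleaves the acetal and the silyl ether to give 19.

Step 13. The side-chain ester may be lost by competing saponification if attack at the hindered C2 is slow. The fallback unmasks the hydroxyquinone before the ester exists and makes the esterification the last event. It sets out from 18 and comes back at 27.
- Thermolysis of 18 in p-xylene at 138 °C gives 3-[3-(tert-butyldimethylsilyloxy)-2,2-dimethylpropyl]-2-methoxy-4-(triethylsilyloxy)naphthalen-1-ol F4.
- (NH4)2Ce(NO3)6 in MeCN–H2O at 0 °C oxidises it to 2-[3-(tert-butyldimethylsilyloxy)-2,2-dimethylpropyl]-3-methoxy-1,4-naphthoquinone F5.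
- Aqueous NaOH in THF, now free of any selectivity problem, gives 2-[3-(tert-butyldimethylsilyloxy)-2,2-dimethylpropyl]-3-hydroxy-1,4-naphthoquinone F6.
- HF·pyridine gives 2-hydroxy-3-(3-hydroxy-2,2-dimethylpropyl)-1,4-naphthoquinone F7.
- Acylation with mixed anhydride 20 and DMAP should take place at the primary alcohol. The delocalised enolate is a poor nucleophile, and any enol ester is a vinylogous anhydride that passes its acyl group on or is cleaved in the NaHCO3 wash. This gives 27.

Step 12. Hydroxyl groups may intercept the ketene, partial inward rotation of the C4 hydroxyl may lead to lactonisation, or the side chain may wear at 138 °C. The fallback gives up the ring construction and joins the side chain to a bought naphthoquinone by three-component reductive alkylation. It sets out from 7 (with 8) and comes back at 27.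
- Mixed anhydride 20 made from 7 is treated with excess 8 and DMAP to give 3-hydroxy-2,2-dimethylpropyl (2E,6S)-6-hydroxy-2,6-dimethylocta-2,7-dienoate F8.
- Dess–Martin periodinane gives 2,2-dimethyl-3-oxopropyl (2E,6S)-6-hydroxy-2,6-dimethylocta-2,7-dienoate F9.
- L-Proline-catalysed Knoevenagel condensation with commercial 2-hydroxy-1,4-naphthoquinone gives the 3-alkylidene-naphthalene-1,2,4-trione F10.
- Hantzsch ester reduces F10 in the same flask to 27.

Further compounds
F1 | step 9 | 4-[3-(tert-butyldimethylsilyloxy)-2,2-dimethylpropyl]-4-hydroxy-2,3-dimethoxycyclobut-2-en-1-one | COC1=C(OC)C(O)(CC(C)(C)CO[Si](C)(C)C(C)(C)C)C1=O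
F2 | step 9 | 2-[3-(tert-butyldimethylsilyloxy)-2,2-dimethylpropyl]-3,4,4-trimethoxycyclobut-2-en-1-one | COC1=C(CC(C)(C)CO[Si](C)(C)C(C)(C)C)C(=O)C1(OC)OC
F3 | step 9 | 2-[3-(tert-butyldimethylsilyloxy)-2,2-dimethylpropyl]-3,4,4-trimethoxy-1-phenylcyclobut-2-en-1-ol | COC1=C(CC(C)(C)CO[Si](C)(C)C(C)(C)C)C(O)(c2ccccc2)C1(OC)OC
F4 | step 13 | 3-[3-(tert-butyldimethylsilyloxy)-2,2-dimethylpropyl]-2-methoxy-4-(triethylsilyloxy)naphthalen-1-ol | COc1c(O)c2ccccc2c(O[Si](CC)(CC)CC)c1CC(C)(C)CO[Si](C)(C)C(C)(C)C
F5 | step 13 | 2-[3-(tert-butyldimethylsilyloxy)-2,2-dimethylpropyl]-3-methoxy-1,4-naphthoquinone | COC1=C(CC(C)(C)CO[Si](C)(C)C(C)(C)C)C(=O)c2ccccc2C1=O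
F6 | step 13 | 2-[3-(tert-butyldimethylsilyloxy)-2,2-dimethylpropyl]-3-hydroxy-1,4-naphthoquinone | CC(C)(CO[Si](C)(C)C(C)(C)C)CC1=C(O)C(=O)c2ccccc2C1=O
F7 | step 13 | 2-hydroxy-3-(3-hydroxy-2,2-dimethylpropyl)-1,4-naphthoquinone | CC(C)(CO)CC1=C(O)C(=O)c2ccccc2C1=O
F8 | step 12 | 3-hydroxy-2,2-dimethylpropyl (2E,6S)-6-hydroxy-2,6-dimethylocta-2,7-dienoate | C=C[C@@](C)(O)CC/C=C(\C)C(=O)OCC(C)(C)CO
F9 | step 12 | 2,2-dimethyl-3-oxopropyl (2E,6S)-6-hydroxy-2,6-dimethylocta-2,7-dienoate | C=C[C@@](C)(O)CC/C=C(\C)C(=O)OCC(C)(C)C=O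
F10 | step 12 | 2,2-dimethyl-3-(1,3,4-trioxo-3,4-dihydronaphthalen-2(1H)-ylidene)propyl (2E,6S)-6-hydroxy-2,6-dimethylocta-2,7-dienoate | C=C[C@@](C)(O)CC/C=C(\C)C(=O)OCC(C)(C)C=C1C(=O)C(=O)c2ccccc2C1=O
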